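Late in Wednesday's flask the product stops moving: its last three readings average 76.2%, while 23.4% of the substrate charged still stands at the last reading. So ask what kind of end state this is, and then how fast the flask approaches it.

all flasks: gas 6.1 mM (held); free catalyst 0.1 mol%
- Wednesday's: substrate 0.032 M; the very flask that is asked about, followed so far
- Sunday's: substrate 0.016 M; run made earlier
- flask: substrate 0.032 M; time 50 min

| run | time / min | product / % | substrate / % |
|---|---|---|---|
| Wednesday's | 8.00 | 58.6 | 41.8 |
| Wednesday's | 15.0 | 71.0 | 29.0 |
| Wednesday's | 25.0 | 75.0 | 24.5 |
| Wednesday's | 30.0 | 76.4 | 24.4 |
| Wednesday's | 40.0 | 75.9 | 23.3 |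
| Wednesday's | 50.0 | 76.2 | 23.4 |
| Sunday's | 1.33 | 11.4 | 87.8 |
| Sunday's | 2.50 | 21.5 | 78.6 |
| Sunday's | 4.00 | 32.4 | 67.3 |
| Sunday's | 5.00 | 38.3 | 61.8 |
| Sunday's | 6.00 | 44.0 | 56.2 |
| Sunday's | 8.00 | 53.1 | 46.3 |

(readings scatter by 0.3 percentage points)

- what is taken out of product is counted as made
- at the start none of the gas is in solution
- additions bring no volume worth counting

- alder: at 50 min add free catalyst, 50.0% of the amount charged, then wait 1.5 h
- birch: at 50 min take out 90% of the product then present, then wait 1.5 h
- maple: change nothing and wait 1.5 h more
- ash: at 50 min add substrate, 50.0% of the amount charged, then wait 1.5 h

* product, in percent of the substrate first charged, at 50 min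
* the option that brings most further product ("none" if no option brings more than 2 percentage points) (alder / birch / maple / ash / none)
* product present, with what was taken out counted in, in percent of the substrate first charged, after birch
* product present, with what was taken out counted in, in percent of the substrate first charged, after maple

Turn the question round. If the stop were an equilibrium, product over substrate would rest at 3.25. Sunday's run reaches a ratio of 1.15, so by its last reading the back reaction would cancel about a third of the forward rate. Yet Sunday's first-order constant reads

0.0978 /min over the first interval, 0.0969 /min over the last.

You therefore read the stop as catalyst that no longer works (catalyst deactivation), not as a balance.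

Waiting, in turn, would pay if the gap, meaning plateau minus product as a fraction of the charge, still exceeded 2 percentage points at 50 min. Wednesday's gap reads

18 points at 8.00 min, 5.2 points at 15.0 min.

Taken as a first-order decay, these two readings give the gap half-life, the time in which the product still to come halves: 3.96 min. Waiting would need a half-life of 25.6 min, and Wednesday's is shorter. Halving on from the second gap:

8.83 halvings leave 0.011 points at 50 min.

So your reckoning puts "now" at the plateau and gives maple less than the margin. Alder brings fresh catalyst to the remaining substrate, so it is your choice.

The forecast gave 76.2% (range 75.8% to 76.6%), 76.5% after birch, 76.4% after maple and alder as best, on the ground “That looks like the catalyst dying”.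

The flask gives 76.3%, 76.8% after birch, 76.4% after maple, and alder as best, with 7.5 points further.

    catalyst intermediate C ⇌ free catalyst + product (K = 0.0140 M, k = 4.60 /s)
    product + catalyst intermediate C → spent catalyst (k = 0.160 /M/s)
    reagent + catalyst intermediate A → catalyst intermediate B (k = 21000 /M/s)
    gas ⇌ reagent, rate k4*(csat - [reagent]) (kL = 0.0370 /s)
    catalyst intermediate B → catalyst intermediate C (k = 17.0 /s)
    substrate + free catalyst ⇌ catalyst intermediate A (K = 15.0 /M, k = 240 /M/s)

Has Wednesday's flask come to rest? The half-life of 3.96 min put 0.011 points still to come at 50 min; maple brought 0.024 points, with free catalyst at 0.0384% and spent catalyst at 99.9% of the catalyst charged at that time. Lend the half-life read in Wednesday's flask, as an assumption, to the neighbour charged with 0.080 M of substrate at the same loading: 50 min then counts 12.6 half-lives, and at that time its simulated state shows spent catalyst at >99.9% of its catalyst and product at 57.7% of its substrate. Wednesday's flask, left ten times as long, stands at 76.4% of the substrate charged as product, with free catalyst at 0%.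

(The readings were generated by integration from invented constants, and the scatter is random.)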